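**Plan**

1. Numbering used throughout: ring A (dihydropyranone) is O1–C2(heptyl)–C3H2–C4(=O)–C4a=C8a; ring B (δ-lactone) is C4a–C5H2–C6(decyl)–O7–C8(=O)–C8a.
2. Retrosynthesis: cut the lactone bond C8–O7 (ring B) first, then C2–C3 and C4–C4a together, which turns the C3–C4 unit of ring A into a diazomethyl ketone on C2; then cut C8a=C4a (olefination) and O1–C8a (O–H insertion).
3. Enabling feature: O1 is both the ether oxygen on the stereocentre C2 and the donor of the enol ether O1–C8a=C4a. An acyl group on C2 can therefore undergo Wolff rearrangement to a ketene whose sp carbon (C4) is held 1,6 to the nucleophilic β-carbon C4a.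
4. Forward: the chain is joined by O–H insertion and Horner–Wadsworth–Emmons olefination, ring A arises by Wolff rearrangement and ketene capture, and ring B closes last by lactonisation. The diazo group, the tert-butyl ester and the silyl ether are helpers that are lost in steps 10 and 11.
5. Stereochemistry: C2 (S) comes from methyl (S)-glycidate and is carried through the 1,2-shift with retention; C6 (R) comes from (R)-1,2-epoxydodecane. No stereocentre is created after the building-block stage.

Key step: step 10

Remark: compounds 11–15 are expected as Z/E mixtures at the C8a=C4a enol ether bond (the Z isomer is drawn); the geometry is of no consequence, because both isomers should give the same 16, in which this bond is endocyclic.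

Step 1
Reactants: 1 (R)-1,2-epoxydodecane
Product: 2 (4R)-tetradec-1-en-4-ol
Conditions: CH2=CHMgBr (1.5 equiv), CuI (10 mol %), THF, −40 → 0 °C; aq. NH4Cl
Reagents that add atoms: vinylmagnesium bromide, C=C[Mg]Br
Why: Copper-catalysed SN2 opening of the terminal epoxide by the Grignard reagent takes place at the unsubstituted carbon, so the carbinol centre (C6 of the target) is untouched and stays R.

Step 2
Reactants: 2 (4R)-tetradec-1-en-4-ol
Product: 3 tert-butyl(dimethyl){[(4R)-tetradec-1-en-4-yl]oxy}silane
Conditions: TBSCl, imidazole, DMF, 25 °C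
Reagents that add atoms: tert-butyldimethylsilyl chloride, CC(C)(C)[Si](C)(C)Cl
Why: Standard silylation of a secondary alcohol; the silyl ether masks the C6 hydroxyl against the base, the acylating agents and the ketene of steps 7–10.

Step 3
Reactants: 3 tert-butyl(dimethyl){[(4R)-tetradec-1-en-4-yl]oxy}silane
Product: 5 (3R)-3-[(tert-butyldimethylsilyl)oxy]tridecanal, via ozonide 4 (not isolated)
Conditions: O3, CH2Cl2, −78 °C; then PPh3, −78 → 25 °C
Reagents that add atoms: ozone, [O-][O+]=O
Why: Ozonolysis of the terminal alkene with reductive work-up gives the aldehyde carbon that becomes C4a, without touching the silyl ether or the stereocentre.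

Step 4
Reactants: 6 methyl (2S)-oxirane-2-carboxylate (methyl (S)-glycidate)
Product: 7 methyl (2S)-2-hydroxynonanoate
Conditions: n-C6H13MgBr (1.2 equiv), CuI (10 mol %), THF, −78 → −40 °C; aq. NH4Cl
Reagents that add atoms: hexylmagnesium bromide, CCCCCC[Mg]Br
Why: Copper-catalysed Grignard opening of a glycidic ester occurs at C3 faster than addition to the ester at low temperature; no bond to C2 is made or broken, so the centre that becomes C2 of the target stays S.

Step 5
Reactants: 8 tert-butyl 2-(dimethoxyphosphoryl)acetate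
Product: 9 tert-butyl 2-diazo-2-(dimethoxyphosphoryl)acetate
Conditions: 4-acetamidobenzenesulfonyl azide, DBU, MeCN, 0 → 25 °C
Reagents that add atoms: 4-acetamidobenzenesulfonyl azide, CC(=O)Nc1ccc(cc1)S(=O)(=O)N=[N+]=[N-]
Why: Regitz diazo transfer to the doubly activated methylene of a phosphonoacetate.

Step 6
Reactants: 7 methyl (2S)-2-hydroxynonanoate; 9 tert-butyl 2-diazo-2-(dimethoxyphosphoryl)acetate
Product: 10 tert-butyl 2-(dimethoxyphosphoryl)-2-{[(2S)-1-methoxy-1-oxononan-2-yl]oxy}acetate (both epimers at the phosphonate carbon)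
Conditions: Rh2(OAc)4 (1 mol %), PhMe, 80 °C, slow addition of 9
Reagents that add atoms: none
Why: Dirhodium-carbenoid O–H insertion into the secondary alcohol makes the O1–C8a bond; the C–O bond of 7 is not broken, so C2 stays S, and the new centre at the phosphonate carbon is erased in step 7.

Step 7
Reactants: 10 tert-butyl 2-(dimethoxyphosphoryl)-2-{[(2S)-1-methoxy-1-oxononan-2-yl]oxy}acetate; 5 (3R)-3-[(tert-butyldimethylsilyl)oxy]tridecanal
Product: 11 tert-butyl (2Z,5R)-5-[(tert-butyldimethylsilyl)oxy]-2-{[(2S)-1-methoxy-1-oxononan-2-yl]oxy}pentadec-2-enoate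
Conditions: LiN(SiMe3)2 (1.0 equiv), THF, −78 °C; then 5, −78 → 0 °C
Reagents that add atoms: none
Why: Horner–Wadsworth–Emmons olefination of the 2-alkoxyphosphonoacetate forms the C8a=C4a enol ether bond; the phosphonate C–H is far more acidic than the C2–H, so one equivalent of base should leave C2 alone.

Step 8
Reactants: 11 tert-butyl (2Z,5R)-5-[(tert-butyldimethylsilyl)oxy]-2-{[(2S)-1-methoxy-1-oxononan-2-yl]oxy}pentadec-2-enoate
Product: 12 (2S)-2-{[(2Z,5R)-1-tert-butoxy-5-[(tert-butyldimethylsilyl)oxy]-1-oxopentadec-2-en-2-yl]oxy}nonanoic acid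
Conditions: LiOH·H2O (1.5 equiv), THF/H2O (3:1), 0 °C; then 1 M HCl to pH 3–4, 0 °C
Reagents that add atoms: lithium hydroxide, [Li+].[OH-]
Why: Saponification distinguishes the unhindered methyl ester from the tert-butyl ester, which resists hydroxide; at 0 °C the α-alkoxy centre C2 should not epimerise.

Step 9
Reactants: 12 (2S)-2-{[(2Z,5R)-1-tert-butoxy-5-[(tert-butyldimethylsilyl)oxy]-1-oxopentadec-2-en-2-yl]oxy}nonanoic acid
Product: 14 tert-butyl (2Z,5R)-5-[(tert-butyldimethylsilyl)oxy]-2-{[(3S)-1-diazo-2-oxodecan-3-yl]oxy}pentadec-2-enoate, via mixed anhydride 13 (not isolated)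
Conditions: i-BuOCOCl, N-methylmorpholine, THF, −15 °C; then CH2N2 (3 equiv), Et2O, −15 → 0 °C
Reagents that add atoms: diazomethane, C=[N+]=[N-]; isobutyl chloroformate, CC(C)COC(Cl)=O (its atoms stay only in 13)
Why: Arndt–Eistert-type acylation of diazomethane by the mixed carbonic anhydride gives the α-diazoketone under near-neutral conditions that do not deprotonate C2; the trisubstituted, donor-substituted enoate should be a poor dipolarophile at 0 °C.

Step 10
Reactants: 14 tert-butyl (2Z,5R)-5-[(tert-butyldimethylsilyl)oxy]-2-{[(3S)-1-diazo-2-oxodecan-3-yl]oxy}pentadec-2-enoate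
Product: 16 tert-butyl (2S)-5-{(2R)-2-[(tert-butyldimethylsilyl)oxy]dodecyl}-2-heptyl-4-oxo-3,4-dihydro-2H-pyran-6-carboxylate, via ketene 15 (not isolated)
Conditions: hν (390 nm LED), dry PhMe (0.005 M), 25 °C; then 80 °C, 1 h
Reagents that add atoms: none
Why: Proposed new method: Excitation of the diazoketone expels N2 with a concerted 1,2-shift of C2 from the acyl carbon to the diazo carbon (Wolff rearrangement), which makes the C2–C3 bond and leaves the old acyl carbon as the sp carbon C4 of alkylketene 15; C4 then lies 1,6 to C4a, the β-carbon of the enol ether O1–C8a=C4a, which adds to it to make the C4–C4a bond, and a proton shift from C4a to C3 restores the C4a=C8a bond as a push–pull β-alkoxy enone. The closest known reaction types are the photochemical Wolff rearrangement followed by intramolecular ketene–alkene capture, ketene–enol ether addition (which normally ends as a cyclobutanone) and the C-acylation of enamines by ketenes; the C–H acylation of a captodative 2-alkoxyacrylate by a tethered ketene is the untested part. Ring A closes in a 6-(enolendo)-exo-dig mode at the ketene carbon. No stereocentre is formed: C2 is carried over because a migrating sp3 carbon keeps its configuration in the Wolff shift, and C6 is remote. The step needs rearrangement to win over carbene cyclopropanation of the enol ether (metal-free photolysis, concerted loss of N2), C4a and not C8a to bond to C4 (the O1 lone pair polarises the alkene toward C4a), and ring closure to win over ketene dimerisation or hydration (high dilution, dry toluene). Collapse of the adduct to a cyclobutanone would need a strained 2-oxabicyclo[2.2.0]hexanone, so the proton shift to the conjugated vinylogous ester should be the open exit, and cleavage of the ring bond C2–O1 is held back because that bond lies near the plane of the C3=C4 enolate.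

Step 11
Reactants: 16 tert-butyl (2S)-5-{(2R)-2-[(tert-butyldimethylsilyl)oxy]dodecyl}-2-heptyl-4-oxo-3,4-dihydro-2H-pyran-6-carboxylate
Product: 19 (2S,6R)-6-decyl-2-heptyl-2,3,5,6-tetrahydropyrano[3,4-b]pyran-4,8-dione (CNP0087259.1), via silyl ether acid 17 (not isolated), via hydroxy acid 18 (not isolated)
Conditions: CF3CO2H/CH2Cl2 (1:3), 0 → 25 °C; then H2O (5 vol %), 25 °C; concentrate from PhMe
Reagents that add atoms: none
Why: Trifluoroacetic acid cleaves the tert-butyl ester (loss of 2-methylpropene) and, once water is added, the silyl ether; the freed C6 hydroxyl and the carboxyl are held cis on the C4a=C8a bond and should close ring B by acid-catalysed 6-exo-trig lactonisation, with both stereocentres untouched.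

**Compound list**

1 | (R)-1,2-epoxydodecane [(2R)-2-decyloxirane] | CCCCCCCCCC[C@@H]1CO1 | starting material
2 | (4R)-tetradec-1-en-4-ol | CCCCCCCCCC[C@@H](O)CC=C | intermediate
3 | tert-butyl(dimethyl){[(4R)-tetradec-1-en-4-yl]oxy}silane | CCCCCCCCCC[C@@H](O[Si](C)(C)C(C)(C)C)CC=C | intermediate
4 | 3-{(2R)-2-[(tert-butyldimethylsilyl)oxy]dodecyl}-1,2,4-trioxolane (ozonide, either configuration at the ring carbon) | CCCCCCCCCC[C@@H](O[Si](C)(C)C(C)(C)C)CC1OCOO1 | intermediate (not isolated)
5 | (3R)-3-[(tert-butyldimethylsilyl)oxy]tridecanal | CCCCCCCCCC[C@@H](O[Si](C)(C)C(C)(C)C)CC=O | intermediate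
6 | methyl (2S)-oxirane-2-carboxylate | COC(=O)[C@@H]1CO1 | starting material
7 | methyl (2S)-2-hydroxynonanoate | CCCCCCC[C@H](O)C(=O)OC | intermediate
8 | tert-butyl 2-(dimethoxyphosphoryl)acetate | COP(=O)(OC)CC(=O)OC(C)(C)C | starting material
9 | tert-butyl 2-diazo-2-(dimethoxyphosphoryl)acetate | COP(=O)(OC)C(=[N+]=[N-])C(=O)OC(C)(C)C | intermediate
10 | tert-butyl 2-(dimethoxyphosphoryl)-2-{[(2S)-1-methoxy-1-oxononan-2-yl]oxy}acetate | CCCCCCC[C@H](OC(C(=O)OC(C)(C)C)P(=O)(OC)OC)C(=O)OC | intermediate
11 | tert-butyl (2Z,5R)-5-[(tert-butyldimethylsilyl)oxy]-2-{[(2S)-1-methoxy-1-oxononan-2-yl]oxy}pentadec-2-enoate | CC(C)(C)OC(=O)/C(O[C@@H](CCCCCCC)C(=O)OC)=C/C[C@@H](CCCCCCCCCC)O[Si](C)(C)C(C)(C)C | intermediate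
12 | (2S)-2-{[(2Z,5R)-1-tert-butoxy-5-[(tert-butyldimethylsilyl)oxy]-1-oxopentadec-2-en-2-yl]oxy}nonanoic acid | CC(C)(C)OC(=O)/C(O[C@@H](CCCCCCC)C(=O)O)=C/C[C@@H](CCCCCCCCCC)O[Si](C)(C)C(C)(C)C | intermediate
13 | mixed anhydride of 12 with isobutyl hydrogen carbonate | CC(C)(C)OC(=O)/C(O[C@@H](CCCCCCC)C(=O)OC(=O)OCC(C)C)=C/C[C@@H](CCCCCCCCCC)O[Si](C)(C)C(C)(C)C | intermediate (not isolated)
14 | tert-butyl (2Z,5R)-5-[(tert-butyldimethylsilyl)oxy]-2-{[(3S)-1-diazo-2-oxodecan-3-yl]oxy}pentadec-2-enoate | CC(C)(C)OC(=O)/C(O[C@@H](CCCCCCC)C(=O)C=[N+]=[N-])=C/C[C@@H](CCCCCCCCCC)O[Si](C)(C)C(C)(C)C | intermediate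
15 | tert-butyl (2Z,5R)-5-[(tert-butyldimethylsilyl)oxy]-2-{[(3S)-1-oxodec-1-en-3-yl]oxy}pentadec-2-enoate (ketene) | CC(C)(C)OC(=O)/C(O[C@@H](CCCCCCC)C=C=O)=C/C[C@@H](CCCCCCCCCC)O[Si](C)(C)C(C)(C)C | intermediate (not isolated)
16 | tert-butyl (2S)-5-{(2R)-2-[(tert-butyldimethylsilyl)oxy]dodecyl}-2-heptyl-4-oxo-3,4-dihydro-2H-pyran-6-carboxylate | CCCCCCC[C@H]1CC(=O)C(C[C@@H](CCCCCCCCCC)O[Si](C)(C)C(C)(C)C)=C(O1)C(=O)OC(C)(C)C | intermediate
17 | (2S)-5-{(2R)-2-[(tert-butyldimethylsilyl)oxy]dodecyl}-2-heptyl-4-oxo-3,4-dihydro-2H-pyran-6-carboxylic acid | CCCCCCC[C@H]1CC(=O)C(C[C@@H](CCCCCCCCCC)O[Si](C)(C)C(C)(C)C)=C(O1)C(=O)O | intermediate (not isolated)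
18 | (2S)-2-heptyl-5-[(2R)-2-hydroxydodecyl]-4-oxo-3,4-dihydro-2H-pyran-6-carboxylic acid | CCCCCCC[C@H]1CC(=O)C(C[C@@H](CCCCCCCCCC)O)=C(O1)C(=O)O | intermediate (not isolated)
19 | (2S,6R)-6-decyl-2-heptyl-2,3,5,6-tetrahydropyrano[3,4-b]pyran-4,8-dione (CNP0087259.1) | CCCCCCCCCC[C@@H]1CC2=C(O[C@@H](CCCCCCC)CC2=O)C(=O)O1 | target

**Step count**

Total: 11 steps. Longest linear sequence: 8 steps (1, 2, 3, 7, 8, 9, 10, 11).

**Steps most likely to fail**

Step 10 (Proposed new method). The weakly nucleophilic captodative alkene may capture the ketene more slowly than the ketene dimerises or is hydrated, the carbene channel may cyclopropanate the enol ether, and opening of the C2–O1 bond after C–C bond formation could erode the configuration at C2. The fallback sets out from diazoketone 14 and makes the two bonds one after the other by known chemistry. Wolff rearrangement in the presence of water (PhCO2Ag cat., Et3N, THF/H2O, 25 °C; Arndt–Eistert homologation) should give the β-alkoxy acid F1, in which the C2–C3 bond is in place with retention. 1-Chloro-N,N,2-trimethylprop-1-en-1-amine (CH2Cl2, 0 °C) should turn it into the acid chloride F2 under neutral conditions. AgOSO2CF3 with 2,6-di-tert-butyl-4-methylpyridine (CH2Cl2, −40 °C) should then close the C4–C4a bond by Friedel–Crafts-type C-acylation of the enol ether, which returns to the route at 16.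

Step 7. The fully substituted, hindered phosphonate carbanion may add slowly to the enolisable β-silyloxy aldehyde, so that aldehyde enolisation, β-elimination of silanolate or base-mediated epimerisation next to the methyl ester compete. The fallback sets out from phosphonate 10 and forms the trisubstituted enol ether by metathesis instead. Olefination of 10 with aqueous formaldehyde (K2CO3, THF/H2O, 25 °C), the least demanding carbonyl partner, should give the 2-alkoxyacrylate F3. Cross-metathesis of F3 with alkene 3 (second-generation Grubbs catalyst, CH2Cl2, 40 °C, F3 in excess) should then give 11, which returns to the route; either alkene geometry serves.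

Step 11. Strong acid may open ring A by retro-oxa-Michael cleavage with loss of configuration at C2, or silyl cleavage and lactonisation may stay incomplete. The fallback sets out from 16 and avoids Brønsted acid. CF3SO3SiMe3 with 2,6-lutidine (CH2Cl2, 0 °C) should convert the tert-butyl ester into the trimethylsilyl ester F4, which aqueous work-up hydrolyses to acid 17. HF·pyridine (THF, 0 °C) should then free hydroxy acid 18. Ring B is closed by carboxyl activation with N,N'-diisopropylcarbodiimide and catalytic DMAP (CH2Cl2, 0 → 25 °C), which returns to the route at 19.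

**Further compounds**

F1 | step 10 | (3S)-3-{[(2Z,5R)-1-tert-butoxy-5-[(tert-butyldimethylsilyl)oxy]-1-oxopentadec-2-en-2-yl]oxy}decanoic acid | CC(C)(C)OC(=O)/C(O[C@@H](CCCCCCC)CC(=O)O)=C/C[C@@H](CCCCCCCCCC)O[Si](C)(C)C(C)(C)C
F2 | step 10 | (3S)-3-{[(2Z,5R)-1-tert-butoxy-5-[(tert-butyldimethylsilyl)oxy]-1-oxopentadec-2-en-2-yl]oxy}decanoyl chloride | CC(C)(C)OC(=O)/C(O[C@@H](CCCCCCC)CC(Cl)=O)=C/C[C@@H](CCCCCCCCCC)O[Si](C)(C)C(C)(C)C
F3 | step 7 | tert-butyl 2-{[(2S)-1-methoxy-1-oxononan-2-yl]oxy}prop-2-enoate | C=C(O[C@@H](CCCCCCC)C(=O)OC)C(=O)OC(C)(C)C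
F4 | step 11 | trimethylsilyl (2S)-5-{(2R)-2-[(tert-butyldimethylsilyl)oxy]dodecyl}-2-heptyl-4-oxo-3,4-dihydro-2H-pyran-6-carboxylate | CCCCCCC[C@H]1CC(=O)C(C[C@@H](CCCCCCCCCC)O[Si](C)(C)C(C)(C)C)=C(O1)C(=O)O[Si](C)(C)C
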